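**Retrosynthetic overview**
1. Target 15 ⇐ spiro-epoxy diol 13 (primary acetylation, then acetate opening of the oxirane) ⇐ allylic diol 12 (allylic-alcohol-directed epoxidation) ⇐ elemane acrylate 10 (ester reduction).
2. 10 ⇐ germacradiene 9 by Cope rearrangement: C5–C10 bond, cyclohexane ring, formed second, in the same flask.
3. 9 ⇐ achiral bromo-enal 8 by catalytic enantioselective chromium allylation macrocyclisation: C6–C7 bond (the farnesyl C1–C10 bond made by the terpene cyclases), ten-membered ring, formed first. It sets C6 and C7; the Cope step relays them to C5 and C10.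
4. 8 ⇐ dialdehyde 5 + methyl acrylate 6 (Baylis–Hillman, allylic bromination); 5 ⇐ (2E,6E)-farnesol 1 (terminal epoxidation, periodate cleavage, allylic oxidation).

Assumption and convention: positions are numbered as in germacranes/elemanes (ring C5–C10, side chain C11–C13), and the oxirane carbon C11 of 13 and 14 is drawn as the epimer expected from the L-tartrate, which is immaterial because C11 is not stereogenic in 15.

**Route**

Step 1
Reactants: 1 (2E,6E)-farnesol
Product: 3 (2E,6E)-10,11-epoxy-3,7,11-trimethyldodeca-2,6-dien-1-ol (racemic at C10), via bromohydrin 2 (not isolated)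
Conditions: NBS, THF/H2O, 0 °C; then K2CO3, MeOH, rt
Reagents that add atoms: water, O (epoxide oxygen); N-bromosuccinimide, O=C1CCC(=O)N1Br (bromine, present in 2 only)
Why: Terminal-selective bromohydrin formation (van Tamelen-type, Markovnikov attack of water on the bromonium ion of the distal alkene) followed by base-induced Williamson closure gives the terminal epoxide; its one stereocentre is racemic and is excised in step 2.

Step 2
Reactants: 3 (2E,6E)-10,11-epoxy-3,7,11-trimethyldodeca-2,6-dien-1-ol
Product: 4 (4E,8E)-10-hydroxy-4,8-dimethyldeca-4,8-dienal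
Conditions: H5IO6, THF/Et2O, 0 °C
Reagents that add atoms: none
Why: Periodic acid opens the trisubstituted epoxide and cleaves the resulting glycol (Malaprade-type cleavage), removing C11–C13 as acetone and leaving the C10 aldehyde; the trisubstituted alkenes and the allylic alcohol are untouched.

Step 3
Reactants: 4 (4E,8E)-10-hydroxy-4,8-dimethyldeca-4,8-dienal
Product: 5 (2E,6E)-3,7-dimethyldeca-2,6-dienedial
Conditions: MnO2, CH2Cl2, rt
Reagents that add atoms: none
Why: Chemoselective allylic oxidation by MnO2 converts only the primary allylic alcohol into the (E)-enal, with the saturated aldehyde and the olefin geometry unchanged.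

Step 4
Reactants: 5 (2E,6E)-3,7-dimethyldeca-2,6-dienedial; 6 methyl acrylate
Product: 7 methyl (6E,10E)-3-hydroxy-6,10-dimethyl-2-methylidene-12-oxododeca-6,10-dienoate (racemic)
Conditions: 6 (3 equiv), 1,4-diazabicyclo[2.2.2]octane (0.5 equiv), MeOH, rt, 3–5 d
Reagents that add atoms: none
Why: Morita–Baylis–Hillman reaction, in which the amine–acrylate zwitterion adds to the unhindered saturated aldehyde much faster than to the β,β-disubstituted enal carbonyl; the new carbinol centre is racemic and is erased in step 5.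

Step 5
Reactants: 7 methyl (6E,10E)-3-hydroxy-6,10-dimethyl-2-methylidene-12-oxododeca-6,10-dienoate
Product: 8 methyl (2Z,6E,10E)-2-(bromomethyl)-6,10-dimethyl-12-oxododeca-2,6,10-trienoate
Conditions: NBS, Me2S, CH2Cl2, 0 °C to rt
Reagents that add atoms: N-bromosuccinimide, O=C1CCC(=O)N1Br
Why: Corey–Kim-type bromination converts the Baylis–Hillman alcohol with allylic transposition (SN2′) into the thermodynamically preferred (2Z)-2-(bromomethyl)enoate, and the enal is inert to the reagent.

Step 6
Reactants: 8 methyl (2Z,6E,10E)-2-(bromomethyl)-6,10-dimethyl-12-oxododeca-2,6,10-trienoate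
Product: 10 methyl 2-[(1S,2S,3S,4S)-4-ethenyl-4-methyl-3-(prop-1-en-2-yl)-2-(trimethylsilyloxy)cyclohexyl]prop-2-enoate, via germacradiene silyl ether 9 (not isolated)
Conditions: CrCl2 (15 mol%), (S,S)-1,8-bis(4-isopropyl-4,5-dihydrooxazol-2-yl)-3,6-diphenyl-9H-carbazole (17 mol%), i-Pr2NEt (30 mol%), Mn powder (3 equiv), Me3SiCl (2 equiv), THF, rt, 8 added over 12 h to 5 mM; filter; PhMe, 110 °C, 8 h
Reagents that add atoms: chlorotrimethylsilane, C[Si](C)(C)Cl
Why: Proposed new method: divalent chromium (regenerated by manganese metal) inserts into the allylic C–Br bond and the ligand-bound allylchromium adds through its γ-carbon (C7) to the enal carbonyl (C6) in a chair-like Zimmerman–Traxler transition state, closing the ten-membered ring with the 6,7-anti relationship imposed by the tether and the aldehyde face chosen by the chiral tridentate ligand, after which Me3SiCl silylates the alkoxide and releases chromium; on heating, the (E,E)-1,5-diene 9 undergoes Cope rearrangement through the chair transition state that keeps the C6 and C7 substituents pseudo-equatorial, relaying these two centres to C5 and C10 of the all-equatorial elemane; the closest known reactions are the racemic chromium-mediated Nozaki–Hiyama–Kishi closure of 12-bromofarnesal-type esters to trans-germacranolide precursors, the intermolecular catalytic enantioselective chromium allylation of aldehydes with 2-(bromomethyl)acrylates, and the thermal germacrene-to-elemene Cope rearrangement.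

Step 7
Reactants: 10 methyl 2-[(1S,2S,3S,4S)-4-ethenyl-4-methyl-3-(prop-1-en-2-yl)-2-(trimethylsilyloxy)cyclohexyl]prop-2-enoate
Product: 12 (1S,2S,3S,6S)-3-ethenyl-6-(3-hydroxyprop-1-en-2-yl)-3-methyl-2-(prop-1-en-2-yl)cyclohexan-1-ol, via silyl ether alcohol 11 (not isolated)
Conditions: i-Bu2AlH (3.5 equiv), CH2Cl2, −78 to 0 °C; then 1 M HCl (aq), 0 °C
Reagents that add atoms: none
Why: 1,2-Hydride reduction of the α-substituted acrylate ester gives the allylic alcohol without touching the isolated alkenes, and the acidic quench hydrolyses the trimethylsilyl ether; no stereocentre is affected.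

Step 8
Reactants: 12 (1S,2S,3S,6S)-3-ethenyl-6-(3-hydroxyprop-1-en-2-yl)-3-methyl-2-(prop-1-en-2-yl)cyclohexan-1-ol
Product: 13 (1R,2S,3S,6R)-3-ethenyl-6-[(2S)-2-(hydroxymethyl)oxiran-2-yl]-3-methyl-2-(prop-1-en-2-yl)cyclohexan-1-ol
Conditions: Ti(OiPr)4 (10 mol%), diisopropyl L-(+)-tartrate (12 mol%), t-BuOOH, 4 Å molecular sieves, CH2Cl2, −20 °C
Reagents that add atoms: tert-butyl hydroperoxide, CC(C)(C)OO
Why: Katsuki–Sharpless titanium–tartrate epoxidation acts only on the allylic-alcohol alkene (the homoallylic C6–OH does not direct under these conditions, and the vinyl and isopropenyl groups are inert); the new C11 centre is set by the tartrate by analogy with simple 2-substituted allyl alcohols and is inconsequential.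

Step 9
Reactants: 13 (1R,2S,3S,6R)-3-ethenyl-6-[(2S)-2-(hydroxymethyl)oxiran-2-yl]-3-methyl-2-(prop-1-en-2-yl)cyclohexan-1-ol
Product: 15 2-[(1R,2R,3S,4S)-4-ethenyl-2-hydroxy-4-methyl-3-(prop-1-en-2-yl)cyclohexyl]-2-hydroxypropane-1,3-diyl diacetate, via epoxy acetate 14 (not isolated)
Conditions: Ac2O (1.1 equiv), pyridine, CH2Cl2, 0 °C; concentrate; then CsOAc, AcOH, DMF, 60 °C
Reagents that add atoms: acetic anhydride, CC(=O)OC(C)=O; acetic acid, CC(=O)O (delivered as caesium acetate, [Cs+].CC(=O)[O-])
Why: Primary-selective acetylation (the secondary C6–OH is flanked by two branched carbons) followed by SN2 opening of the 2,2-disubstituted oxirane at its CH2 terminus by acetate gives the tertiary alcohol and the second primary acetate; C11 ceases to be stereogenic, and any acyl migration converges on the same primary diacetate.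

**Compound list**
1 | (2E,6E)-farnesol | CC(C)=CCC/C(C)=C/CC/C(C)=C/CO | starting material
2 | (2E,6E)-10-bromo-3,7,11-trimethyldodeca-2,6-diene-1,11-diol (racemic) | CC(C)(O)C(Br)CC/C(C)=C/CC/C(C)=C/CO | intermediate (not isolated)
3 | (2E,6E)-10,11-epoxy-3,7,11-trimethyldodeca-2,6-dien-1-ol (racemic) | CC1(C)OC1CC/C(C)=C/CC/C(C)=C/CO | intermediate
4 | (4E,8E)-10-hydroxy-4,8-dimethyldeca-4,8-dienal | O=CCC/C(C)=C/CC/C(C)=C/CO | intermediate
5 | (2E,6E)-3,7-dimethyldeca-2,6-dienedial | O=CCC/C(C)=C/CC/C(C)=C/C=O | intermediate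
6 | methyl acrylate | C=CC(=O)OC | starting material
7 | methyl (6E,10E)-3-hydroxy-6,10-dimethyl-2-methylidene-12-oxododeca-6,10-dienoate (racemic) | COC(=O)C(=C)C(O)CC/C(C)=C/CC/C(C)=C/C=O | intermediate
8 | methyl (2Z,6E,10E)-2-(bromomethyl)-6,10-dimethyl-12-oxododeca-2,6,10-trienoate | COC(=O)/C(CBr)=C/CC/C(C)=C/CC/C(C)=C/C=O | intermediate
9 | methyl 2-[(1S,2R,3E,7E)-4,8-dimethyl-2-(trimethylsilyloxy)cyclodeca-3,7-dien-1-yl]prop-2-enoate | C/C1=C\CC/C(C)=C/[C@@H](O[Si](C)(C)C)[C@H](C(=C)C(=O)OC)CC1 | intermediate (not isolated)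
10 | methyl 2-[(1S,2S,3S,4S)-4-ethenyl-4-methyl-3-(prop-1-en-2-yl)-2-(trimethylsilyloxy)cyclohexyl]prop-2-enoate | C=C[C@]1(C)CC[C@@H](C(=C)C(=O)OC)[C@H](O[Si](C)(C)C)[C@H]1C(=C)C | intermediate
11 | 2-[(1S,2S,3S,4S)-4-ethenyl-4-methyl-3-(prop-1-en-2-yl)-2-(trimethylsilyloxy)cyclohexyl]prop-2-en-1-ol | C=C[C@]1(C)CC[C@@H](C(=C)CO)[C@H](O[Si](C)(C)C)[C@H]1C(=C)C | intermediate (not isolated)
12 | (1S,2S,3S,6S)-3-ethenyl-6-(3-hydroxyprop-1-en-2-yl)-3-methyl-2-(prop-1-en-2-yl)cyclohexan-1-ol | C=C[C@]1(C)CC[C@@H](C(=C)CO)[C@H](O)[C@H]1C(=C)C | intermediate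
13 | (1R,2S,3S,6R)-3-ethenyl-6-[(2S)-2-(hydroxymethyl)oxiran-2-yl]-3-methyl-2-(prop-1-en-2-yl)cyclohexan-1-ol | C=C[C@]1(C)CC[C@@H]([C@]2(CO)CO2)[C@H](O)[C@H]1C(=C)C | intermediate
14 | [(2R)-2-[(1R,2R,3S,4S)-4-ethenyl-2-hydroxy-4-methyl-3-(prop-1-en-2-yl)cyclohexyl]oxiran-2-yl]methyl acetate | C=C[C@]1(C)CC[C@@H]([C@]2(COC(C)=O)CO2)[C@H](O)[C@H]1C(=C)C | intermediate (not isolated)
15 | 2-[(1R,2R,3S,4S)-4-ethenyl-2-hydroxy-4-methyl-3-(prop-1-en-2-yl)cyclohexyl]-2-hydroxypropane-1,3-diyl diacetate | C=C[C@]1(C)CC[C@@H](C(O)(COC(C)=O)COC(C)=O)[C@H](O)[C@H]1C(=C)C | target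

**Totals and risks**
Total step count: 9. Longest linear sequence: 9 steps (1 to 15; 6 enters at step 4).

Most likely to fail, step 6: the enantioselective macrocyclisation is untested. The sense of induction of the (S,S)-ligand is assumed, and its mirror image would be used if it delivers the antipode. An uncatalysed manganese-mediated background reaction or oligomerisation could erode ee and yield. The fallback sets out from 8 and replaces asymmetric catalysis by resolution. Ring closure with stoichiometric CrCl2 in THF at high dilution without ligand gives racemic anti-configured methyl 2-[(1S*,2R*,3E,7E)-2-hydroxy-4,8-dimethylcyclodeca-3,7-dien-1-yl]prop-2-enoate F1. Esterification with (S)-2-methoxy-2-phenylacetic acid (DCC, DMAP) and separation of the diastereomers gives methyl 2-[(1S,2R,3E,7E)-2-{[(2S)-2-methoxy-2-phenylacetyl]oxy}-4,8-dimethylcyclodeca-3,7-dien-1-yl]prop-2-enoate F2. Cope rearrangement in toluene at 110 °C gives methyl 2-[(1S,2S,3S,4S)-4-ethenyl-2-{[(2S)-2-methoxy-2-phenylacetyl]oxy}-4-methyl-3-(prop-1-en-2-yl)cyclohexyl]prop-2-enoate F3. Reduction of both esters with i-Bu2AlH comes back to the route at 12.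

Second, step 4: the Baylis–Hillman reaction of an enolisable aldehyde is slow, and the amine may isomerise or add to the enal. The fallback sets out from 4, before the enal exists. The α-(methoxycarbonyl)vinylalane generated from methyl propiolate with i-Bu2AlH/HMPA in THF is added to the aldehyde of 4, giving methyl (6E,10E)-3,12-dihydroxy-6,10-dimethyl-2-methylidenedodeca-6,10-dienoate F4. MnO2 then oxidises only its primary, electron-rich allylic alcohol, which comes back to the route at 7.

Third, step 9: the free C6–OH or the neighbouring acetate may open the oxirane, and the one-flask sequence may over- or under-acetylate. The fallback sets out from 13. The oxirane is hydrolysed with aqueous NaOH in t-BuOH at 70 °C (the Payne rearrangement is degenerate here) to 2-[(1R,2R,3S,4S)-4-ethenyl-2-hydroxy-4-methyl-3-(prop-1-en-2-yl)cyclohexyl]propane-1,2,3-triol F5. The two primary hydroxyls are then acetylated selectively with AcCl and 2,4,6-collidine in CH2Cl2 at −78 °C, which comes back to the route at 15.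

Further compounds
F1 | step 6 | methyl 2-[(1S*,2R*,3E,7E)-2-hydroxy-4,8-dimethylcyclodeca-3,7-dien-1-yl]prop-2-enoate (racemate, both enantiomers written) | C/C1=C\CC/C(C)=C/[C@@H](O)[C@H](C(=C)C(=O)OC)CC1.C/C1=C\CC/C(C)=C/[C@H](O)[C@@H](C(=C)C(=O)OC)CC1
F2 | step 6 | methyl 2-[(1S,2R,3E,7E)-2-{[(2S)-2-methoxy-2-phenylacetyl]oxy}-4,8-dimethylcyclodeca-3,7-dien-1-yl]prop-2-enoate | C/C1=C\CC/C(C)=C/[C@@H](OC(=O)[C@@H](OC)c2ccccc2)[C@H](C(=C)C(=O)OC)CC1
F3 | step 6 | methyl 2-[(1S,2S,3S,4S)-4-ethenyl-2-{[(2S)-2-methoxy-2-phenylacetyl]oxy}-4-methyl-3-(prop-1-en-2-yl)cyclohexyl]prop-2-enoate | C=C[C@]1(C)CC[C@@H](C(=C)C(=O)OC)[C@H](OC(=O)[C@@H](OC)c2ccccc2)[C@H]1C(=C)C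
F4 | step 4 | methyl (6E,10E)-3,12-dihydroxy-6,10-dimethyl-2-methylidenedodeca-6,10-dienoate (racemic) | COC(=O)C(=C)C(O)CC/C(C)=C/CC/C(C)=C/CO
F5 | step 9 | 2-[(1R,2R,3S,4S)-4-ethenyl-2-hydroxy-4-methyl-3-(prop-1-en-2-yl)cyclohexyl]propane-1,2,3-triol | C=C[C@]1(C)CC[C@@H](C(O)(CO)CO)[C@H](O)[C@H]1C(=C)C
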